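The runs are simulated with made-up constants, noise included.

Target in the east flask, which is the flask asked about, climbs from nothing to 20.6% at 0.333 min and stands at 53.7% at 1.00 min. Over the same span the reading of solid substrate drops from 59.9% to 0%, and that is the knee of the curve.

| setting | east | north-east | flask |
|---|---|---|---|
| solid substrate | 0.20 mM | 0.20 mM | 0.20 mM |
| partner | 0.30 mM | 0.45 mM | 0.300 mM |
| initiator | 5 µM | 5 µM | 5.0 µM |
| remark | the very flask that is asked about, followed so far | run made earlier |  |
| time |  |  | 50 min |

| run | time / min | target / % | solid substrate / % |
|---|---|---|---|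
| east | 0.333 | 20.6 | 59.9 |
| east | 1.00 | 53.7 | 0 |
| east | 1.50 | 52.6 | 0 |
| east | 2.50 | 47.5 | 0.7 |
| east | 4.00 | 40.2 | 0 |
| east | 5.00 | 36.3 | 0 |
| east | 6.00 | 33.3 | 0.2 |
| north-east | 1.50 | 46.7 | 0.3 |
| north-east | 2.50 | 35.6 | 0.2 |
| north-east | 4.00 | 26.6 | 0 |
| north-east | 6.00 | 16.8 | 0 |
| north-east | 8.00 | 10.9 | 0 |
| north-east | 12.0 | 4.8 | 0 |
| north-east | 20.0 | 2.3 | 0.5 |

(scatter of a reading: 0.5 percentage points)

- the moment within 50 min at which there is most target
- the amount of target, in percent of the solid substrate charged, at that time

Now draw the fall. Between 2.50 min and 6.00 min the east target drops with a first-order constant of 0.101 min⁻¹. The north-east run covers a like span of target between 1.50 min and 4.00 min, and there the constant is 0.225 min⁻¹, faster with more partner charged. So take the loss as pseudo-first-order in target, with a constant that grows with c partner, and define the partner sensitivity, the extra constant per unit of extra partner: 13.7 M⁻¹ s⁻¹. Take this sensitivity times c partner as an estimate of the loss constant on the stretches of the fall that these two constants were read from, and not on the rise.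

Run the east fall back to 1.00 min: it gives 55.3%, which is 1.6 percentage points above the reading, against a scatter of 0.5 points. Target is therefore still being made there, and I put the top a little past 1.00 min, between those two values. The half-life of the fall, 6.83 min, is short against 50 min, so the time limit plays no part.

The forecast says 54% at 1.1 min, holding that “formation is nearly finished but not quite”.

The flask gives 54.4% at 1.15 min, and at 1.72 min target still stands at 51.5%.

    partner + target → over-reaction product (k = 17.7 M⁻¹ s⁻¹)
    starting material + initiating radical → chain carrier (k = 1.69 × 10⁷ M⁻¹ s⁻¹)
    starting material + target → side product (k = 345 M⁻¹ s⁻¹)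
    partner + chain carrier → target + initiating radical (k = 5.84 × 10⁷ M⁻¹ s⁻¹)
    initiator → 2 initiating radical (k = 0.00611 s⁻¹)
    2 initiating radical → ended chains (k = 7.60 × 10⁸ M⁻¹ s⁻¹)
    solid substrate ⇌ starting material, rate k7*(cs7 - [starting material]) while solid is left; crystals form when [starting material] > cs7 (solubility = 0.0880 mM, k = 0.0592 s⁻¹)

Use the sensitivity, which stays an estimate from the readings, on this flask at 5.00 min: starting material is 0% and partner is 28.6% of its charge, so the estimated loss constant is 0.0706 min⁻¹. In the neighbour charged with 1.2 mM of partner, starting material is 0% and 74.4% of the partner charge stands at 50.0 min, so the same estimate puts the half-life of target there at about 0.944 min, and target in that neighbour is 0%.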